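**Retrosynthetic overview**
- Sophoranone (2S) is cut at the C2–aryl bond into 7-hydroxy-8-prenylchromone and a 4-hydroxy-3,5-diprenylphenyl boronate. A catalyst-controlled rhodium 1,4-addition sets the only stereocentre in the last step.
- The chromone is cut into two acyclic pieces, a 2-prenyl Chan-type bis(silyloxy)diene and penta-1,4-diyn-3-one. One pot gives Diels–Alder addition, loss of methanol (ring A), then 6-endo oxa-Michael closure onto the second alkyne arm (ring C).
- The diene comes from methyl acetoacetate and prenyl bromide, so the C8 prenyl group is placed without any late C-prenylation. The diynone comes from ethyl formate and ethynylmagnesium bromide.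
- Ring B is bought as 2,6-dibromophenol: double Stille prenylation, then sterically directed C–H borylation.
- Ring order: A, then C in the same flask; ring B is attached, not built.

Assumption: the descriptor in the target SMILES decodes to 2S, and ethynylmagnesium bromide (THF solution) and tributyl(prenyl)stannane are taken as commercial reagents.

**Route**

Step 1
Reactants: 1 methyl acetoacetate (1.5 equiv); 2 prenyl bromide (1-bromo-3-methylbut-2-ene)
Product: 3 methyl 2-acetyl-5-methylhex-4-enoate (racemic)
Conditions: K2CO3 (1.2 equiv), acetone, reflux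
Reagents that add atoms: none
Why: Acetoacetic ester alkylation (SN2 of the stabilised enolate on the primary allylic bromide); excess 1 limits dialkylation, and the racemic centre becomes sp2 in step 2.

Step 2
Reactants: 3 methyl 2-acetyl-5-methylhex-4-enoate
Product: 5 1-methoxy-2-(3-methylbut-2-enyl)-1,3-bis(trimethylsilyloxy)buta-1,3-diene, via mono-silyl enol ether 4 (not isolated)
Conditions: LiN(iPr)2 (1.1 equiv), THF, −78 °C, TMSCl; then LiN(iPr)2 (1.3 equiv), −78 °C, TMSCl, to 0 °C; hexane, filter under Ar, use crude
Reagents that add atoms: chlorotrimethylsilane, C[Si](C)(C)Cl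
Why: Chan-type bis(silyloxy)diene synthesis, by O-silylation of the β-ketoester enolate, then γ-deprotonation of the silyl enol ether and a second O-silylation; alkene geometry is irrelevant because that carbon becomes aromatic.

Step 3
Reactants: 6 ethyl formate; 7 ethynylmagnesium bromide (2.2 equiv)
Product: 8 penta-1,4-diyn-3-ol
Conditions: THF, 0 °C to rt; dilute aq. HCl work-up
Reagents that add atoms: none
Why: Double Grignard addition to a formate ester gives the symmetrical secondary carbinol.

Step 4
Reactants: 8 penta-1,4-diyn-3-ol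
Product: 9 penta-1,4-diyn-3-one
Conditions: activated MnO2 (10 equiv), CH2Cl2, 0 °C to rt; filter, use the cold solution at once
Reagents that add atoms: none
Why: MnO2 oxidation of a doubly propargylic alcohol; the volatile, irritant ketone is never concentrated.

Step 5
Reactants: 5 1-methoxy-2-(3-methylbut-2-enyl)-1,3-bis(trimethylsilyloxy)buta-1,3-diene; 9 penta-1,4-diyn-3-one (1.5 equiv)
Product: 13 7-hydroxy-8-(3-methylbut-2-enyl)-4H-chromen-4-one, via Diels–Alder adduct 10 (not isolated), via aryl ynone bis-silyl ether 11 (not isolated), via dihydroxyaryl ynone 12 (not isolated)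
Conditions: 5 added slowly to 9, CH2Cl2/toluene, −40 °C to rt; then MeOH, K2CO3 (0.2 equiv), rt; aq. NH4Cl
Reagents that add atoms: none
Why: Proposed new method: the diene adds to one ynone arm with the usual Diels–Alder regiochemistry (CH2 terminus to the alkyne CH, ketene-acetal carbon to the acyl-bearing carbon), adduct 10 aromatises by loss of methanol as in Danishefsky–Brassard resorcinol syntheses from acetylenic ketones, and methanolysis frees the ortho phenol, which closes onto the remaining ynone arm by 6-endo-dig oxa-Michael addition (the standard chromone closure of o-hydroxyaryl ynones); the untested element is running these known events in one pot on a cross-conjugated diynone, and no lasting stereocentre is formed.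

Step 6
Reactants: 14 2,6-dibromophenol; 15 tributyl(3-methylbut-2-enyl)stannane (2.4 equiv)
Product: 16 2,6-bis(3-methylbut-2-enyl)phenol
Conditions: Pd(PPh3)4 (5 mol %), DMF, 100 °C
Reagents that add atoms: none
Why: Double Stille coupling; bond formation at the unsubstituted allyl terminus gives the linear prenyl groups, and the free phenol is tolerated under these neutral conditions.

Step 7
Reactants: 16 2,6-bis(3-methylbut-2-enyl)phenol
Product: 17 2,6-bis(3-methylbut-2-enyl)-4-(4,4,5,5-tetramethyl-1,3,2-dioxaborolan-2-yl)phenol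
Conditions: [Ir(OMe)(cod)]2 (1.5 mol %), 4,4'-di-tert-butyl-2,2'-bipyridine (3 mol %), B2pin2 (1.5 equiv), THF, 60 °C; H2O work-up
Reagents that add atoms: bis(pinacolato)diboron, CC1(C)OB(OC1(C)C)B1OC(C)(C)C(C)(C)O1
Why: Hartwig–Miyaura C–H borylation is sterically controlled, so only the ring C–H with no ortho substituent (para to oxygen) reacts; the phenol is masked in the flask as its O-boryl ether and freed on work-up, and trisubstituted alkenes are poor hydroboration substrates.

Step 8
Reactants: 13 7-hydroxy-8-(3-methylbut-2-enyl)-4H-chromen-4-one; 17 2,6-bis(3-methylbut-2-enyl)-4-(4,4,5,5-tetramethyl-1,3,2-dioxaborolan-2-yl)phenol (2.5 equiv)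
Product: 18 sophoranone, (2S)-7-hydroxy-2-[4-hydroxy-3,5-bis(3-methylbut-2-enyl)phenyl]-8-(3-methylbut-2-enyl)-2,3-dihydro-4H-chromen-4-one
Conditions: [Rh(OH)((S)-BINAP)]2 (3 mol %), 1,4-dioxane/H2O 10:1, 50 °C
Reagents that add atoms: none
Why: Hayashi–Miyaura asymmetric 1,4-addition, in which the Rh–aryl intermediate inserts the chromone C2=C3 bond on the face set by the (S)-BINAP pocket; this is the enone face that gives (S)-3-arylcyclohexanones and maps onto 2S here (assigned by analogy, to be confirmed by CD), and base-free hydrolysis of the rhodium enolate avoids retro-oxa-Michael racemisation.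

**Compound list**

1 | methyl acetoacetate | CC(=O)CC(=O)OC | starting material
2 | prenyl bromide (1-bromo-3-methylbut-2-ene) | CC(C)=CCBr | starting material
3 | methyl 2-acetyl-5-methylhex-4-enoate (racemic) | CC(=O)C(CC=C(C)C)C(=O)OC | intermediate
4 | methyl 2-(3-methylbut-2-enyl)-3-(trimethylsilyloxy)but-2-enoate (E/Z mixture) | CC(O[Si](C)(C)C)=C(CC=C(C)C)C(=O)OC | intermediate
5 | 1-methoxy-2-(3-methylbut-2-enyl)-1,3-bis(trimethylsilyloxy)buta-1,3-diene (ketene acetal geometry uncontrolled) | C=C(O[Si](C)(C)C)C(CC=C(C)C)=C(OC)O[Si](C)(C)C | intermediate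
6 | ethyl formate | CCOC=O | starting material
7 | ethynylmagnesium bromide | C#C[Mg]Br | starting material
8 | penta-1,4-diyn-3-ol | C#CC(O)C#C | intermediate
9 | penta-1,4-diyn-3-one | C#CC(=O)C#C | intermediate
10 | 1-[6-methoxy-5-(3-methylbut-2-enyl)-4,6-bis(trimethylsilyloxy)cyclohexa-1,4-dien-1-yl]prop-2-yn-1-one (racemic) | C#CC(=O)C1=CCC(O[Si](C)(C)C)=C(CC=C(C)C)C1(OC)O[Si](C)(C)C | intermediate
11 | 1-[3-(3-methylbut-2-enyl)-2,4-bis(trimethylsilyloxy)phenyl]prop-2-yn-1-one | C#CC(=O)c1ccc(O[Si](C)(C)C)c(CC=C(C)C)c1O[Si](C)(C)C | intermediate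
12 | 1-[2,4-dihydroxy-3-(3-methylbut-2-enyl)phenyl]prop-2-yn-1-one | C#CC(=O)c1ccc(O)c(CC=C(C)C)c1O | intermediate
13 | 7-hydroxy-8-(3-methylbut-2-enyl)-4H-chromen-4-one | CC(C)=CCc1c(O)ccc2c(=O)ccoc12 | intermediate
14 | 2,6-dibromophenol | Oc1c(Br)cccc1Br | starting material
15 | tributyl(3-methylbut-2-enyl)stannane | CCCC[Sn](CCCC)(CCCC)CC=C(C)C | starting material
16 | 2,6-bis(3-methylbut-2-enyl)phenol | CC(C)=CCc1cccc(CC=C(C)C)c1O | intermediate
17 | 2,6-bis(3-methylbut-2-enyl)-4-(4,4,5,5-tetramethyl-1,3,2-dioxaborolan-2-yl)phenol | CC(C)=CCc1cc(B2OC(C)(C)C(C)(C)O2)cc(CC=C(C)C)c1O | intermediate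
18 | sophoranone, (2S)-7-hydroxy-2-[4-hydroxy-3,5-bis(3-methylbut-2-enyl)phenyl]-8-(3-methylbut-2-enyl)-2,3-dihydro-4H-chromen-4-one | CC(C)=CCc1cc([C@@H]2CC(=O)c3ccc(O)c(CC=C(C)C)c3O2)cc(CC=C(C)C)c1O | target

**Summary**

Total step count: 8. Longest linear sequence: 4 steps (1, 2, 5, 8; equally 3, 4, 5, 8).

Steps most likely to fail:

Step 5. The diynone may polymerise or take up two dienes, adduct 10 may lose silanol instead of methanol (giving a 2-methoxyaryl ketone that cannot cyclise), or the second arm may not close cleanly. The fallback builds the two rings one at a time. It sets out from 5: Diels–Alder addition and aromatisation with commercial but-3-yn-2-one (toluene, rt, then K2CO3/MeOH) gives 1-[2,4-dihydroxy-3-(3-methylbut-2-enyl)phenyl]ethanone F1. Heating F1 with N,N-dimethylformamide dimethyl acetal in toluene gives (E)-3-(dimethylamino)-1-[2,4-dihydroxy-3-(3-methylbut-2-enyl)phenyl]prop-2-en-1-one F2. Dilute HCl in CH2Cl2 closes F2 with loss of dimethylamine, and the route is rejoined at 13.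

Step 8. Chromones are sluggish acceptors, the pinacol ester transmetalates slowly without base, and the facial sense rests on analogy. The fallback gives up catalyst control and resolves. It sets out from 13 and 17: the more active achiral [Rh(OH)(cod)]2 in dioxane/H2O gives racemic sophoranone F3. Preparative chromatography on a chiral stationary phase delivers 18. The unwanted (2R)-sophoranone F4 is racemised with catalytic K2CO3 in MeOH (reversible ring opening to the chalcone) and recycled; the route is rejoined at 18.

Step 7. The [Ir(OMe)(cod)]2-derived catalyst may hydroborate or isomerise a prenyl group, or stall on the hindered O-boryl phenol. The fallback brings the handle for boron in from the start. It sets out from 15: double Stille coupling with commercial 2,6-dibromo-4-chlorophenol (Pd(PPh3)4, DMF, 100 °C; the C–Cl bond is untouched) gives 4-chloro-2,6-bis(3-methylbut-2-enyl)phenol F5. Miyaura borylation of this aryl chloride (Pd2(dba)3, XPhos, B2pin2, KOAc, dioxane, 100 °C) rejoins the route at 17.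

**Further compounds**

F1 | step 5 | 1-[2,4-dihydroxy-3-(3-methylbut-2-enyl)phenyl]ethanone | CC(=O)c1ccc(O)c(CC=C(C)C)c1O
F2 | step 5 | (E)-3-(dimethylamino)-1-[2,4-dihydroxy-3-(3-methylbut-2-enyl)phenyl]prop-2-en-1-one | CN(C)/C=C/C(=O)c1ccc(O)c(CC=C(C)C)c1O
F3 | step 8 | racemic sophoranone | CC(C)=CCc1cc(C2CC(=O)c3ccc(O)c(CC=C(C)C)c3O2)cc(CC=C(C)C)c1O
F4 | step 8 | (2R)-sophoranone | CC(C)=CCc1cc([C@H]2CC(=O)c3ccc(O)c(CC=C(C)C)c3O2)cc(CC=C(C)C)c1O
F5 | step 7 | 4-chloro-2,6-bis(3-methylbut-2-enyl)phenol | CC(C)=CCc1cc(Cl)cc(CC=C(C)C)c1O
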